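## Structural features

The target is a trans-fused perhydroazulene (cyclopentane fused to cycloheptane) joined through a benzylic CH to a 3,5-diformylphloroglucinol. Azulene numbering is used throughout: C1 quaternary, C3a and C8a ring fusion, C4 carbinol, C7 isopropenyl-bearing, C1′ benzylic. Five stereocentres are contiguous (C4–C3a–C8a–C1–C1′) and two of them are fully substituted (C4 with CH3/OH, C1 with CH3/side chain); C7 stands apart, two CH2 groups from C4 and one from C8a. The C3a hydrogen is cis to the C4 hydroxyl and the C1 methyl, and trans to the C8a hydrogen, the C4 methyl and the isopropenyl group. Fragile groups are the tertiary alcohol (elimination), the isopropenyl alkene (acid, hydrogenation) and the electron-rich triphenol with its two aldehydes (bases, nucleophiles, oxidants), so these appear last. The real difficulty is the crowded C4–C3a bond between a fully substituted carbinol carbon and a ring-fusion carbon, then the trans ring fusion and the benzylic centre, both beside quaternary C1. The key step uses the seven-membered ring: C7 can be the ester-bearing carbon of a cyclopropane, C5=C6 and C8=C8a the alkenes of a cyclohepta-1,4-diene, and C4–C3a the σ-bond made when a cis-divinylcyclopropane (one vinyl a silyl enol ether, the other the cyclopentene) rearranges.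

## Logic of the disconnections

35 ⇒ 34 ⇒ 32. The O–Si bond at C4 and then the two ring C–CHO bonds are cut last. Aldehydes and free phenols would not survive the organometallic, olefination or hydrogenation steps; the two open ring positions of 32 are each flanked by two hydroxyls. The gain is a plain 2-alkylphloroglucinol. The demand is formylation and desilylation that spare the isopropenyl group and do not dehydrate C4.

32 ⇒ 31 ⇒ 30 ⇒ 28 (through 29). The aryl acetal C–O bonds are cut, then the C=CH2 bond of the isopropenyl group, then the acetyl C–CH3 bond back to the ester. The terminal alkene cannot coexist with the hydrogenation that makes the isobutyl group, so it is formed afterwards from the ester carried since the cyclopropanation. The gain is one robust ester in place of a sensitive alkene through steps 13–19. The demand is that C7, α to the carbonyl, is not epimerised in steps 20 and 21.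

28 ⇒ 27 ⇒ 25 + 26. The C1′–CH2 bond is cut. Ionisation of 25 gives a benzylic cation stabilised by three oxygens and flanked by a quaternary carbon, so it cannot eliminate. A π-nucleophile (26) is used instead of an isobutyl metal, whose β-hydrogen would reduce so hindered a cation; the alkene of 27 is then saturated. The gain is the benzylic stereocentre and the whole side chain from a carbinol whose own configuration is irrelevant. The demand is that 1,2-induction from C1 favours the R configuration.

25 ⇒ 21 + 23 (via 24); 23 ⇒ 22. The C1′–aryl bond is cut. The neopentyl aldehyde 21 cannot enolise, and 24 forms by lithiation between two acetal oxygens. The demand is that the aldehyde reacts faster than the ester of 21.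

21 ⇒ 20 ⇒ 19 ⇒ 18. These are functional-group changes: aldehyde back to alcohol, four C–H bonds back to two alkenes, O–H back to O–Si. The free CH2OH on C1 lies on the face where the C8a hydrogen is needed and directs a cationic iridium catalyst. This replaces a radical hydrogen-atom-transfer reduction, whose facial outcome beside a quaternary centre is hard to foresee. The gain is a substrate-directed trans fusion with both alkenes reduced at once. The demand is that only the primary silyl ether of 18 is removed; a free C4 hydroxyl would direct to the wrong face.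

18 ⇒ 17 (key). C4–C3a is cut and the cyclopropane bond between the two vinyl-bearing carbons is re-formed. Re-deriving the boat geometry confirms 17 and 18 as drawn: inside (Z) substituents end mutually cis, outside ones mutually cis, and the ester trans to both vinyls ends on the face of the outside groups. The cyclopropane configuration of 17 places the new bond syn to the CH2OSi group on C1, which is what 35 requires. No constitution or configuration needs correcting. The repairs lie in how 17 is reached and how 18 is carried on. The gain is one ring, one skeletal bond and two stereocentres, with the C4 oxygen and methyl already in place. The demand is a single Z enol ether, and a rearrangement that proceeds although the siloxy group points inside the boat.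

17 ⇒ 16 ⇒ 15 ⇒ 12 + 13 (through 14). The enol O–Si bond is cut, the ketone returned to a carbinol, and both cyclopropane bonds to the ester carbon are cut. A Z-alkene plus a carbenoid gives the cis-disubstituted cyclopropane with the ester anti in one step. The demands are that the carbene chooses the disubstituted alkene of the diene, the anti mode and one alkene face under ligand control. The side-chain carbinol must be masked during carbene transfer (O–H insertion); it is a triethylsilyl ether released directly afterwards. Enolisation of 16 must go to the inner CH2 and give the Z isomer.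

12 ⇒ 11 ⇒ 8 + 10; 10 ⇒ 9. Two alkene hydrogens are removed and the sp2–sp bond is cut. The cis geometry comes from alkyne semi-hydrogenation and the union is convergent. The demand is to stop at the diene.

8 ⇒ 7 ⇒ 6 ⇒ 5 ⇒ 3 (via 4) ⇒ 1 + 2. O–Si, the ester reduction, O–Tf and the quaternary C–CH3 bond are undone. The quaternary centre is the only stereocentre bought from outside; a chelated chiral lithioenamine sets it on a β-keto ester. The ketone then gives one enol triflate because only one α-position carries hydrogen. The demand is high facial selectivity in the methylation.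

## Other disconnections considered

Alternative 1: The cut is the arene itself. Heating the siloxyalkyne A2 with 3-ethoxycyclobut-2-en-1-one A3 would open A3 to a vinylketene, add it to the alkyne, and after 4π opening and 6π closure give the phenol A1 (Danheiser benzannulation). The two alkyne carbons become the ring carbon carrying the side chain and its silyloxy neighbour.
- In favour: the arene forms under neutral heat after every terpene stereocentre is in place, with three differentiated oxygens, fixed regiochemistry, and no benzylic cation.
- Against: the benzylic centre must already exist as a propargylic centre beside the quaternary carbon, so the 1,2-induction problem is moved, not solved. A2 needs a multi-step homologation of a hindered carbonyl. A1 still needs two formylations and cleavage of an aryl ethyl ether, which calls for strong Lewis acid that the isopropenyl group and tertiary alcohol would not tolerate.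
- Comparison: it addresses the arene and leaves the hydroazulene unsolved, so it complements the chosen plan more than it competes. On the arene-forming event it is the better of the two (no cation, no hydride-transfer problem, isopropenyl tolerated, no ordering constraint from a hydrogenation). The two plans are equal in needing late diformylation. It is weaker on deprotection and on step count.

Alternative 2: The cut is both ring-closing alkenes. The second-generation Grubbs catalyst would load at the allyl group of dienyne A5, close the cyclopentene onto the alkyne and relay the new carbene onto the propenyl group, giving diene A4 with C3=C3a and C4=C5.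
- In favour: two rings and two C=C bonds in one catalytic step, no strained intermediate, broad functional-group tolerance.
- Against: in A4, C4 is an sp2 carbon and C3a has no hydrogen. The tertiary carbinol would need regio- and face-selective hydration of one alkene of a 1,3-diene, and C3a–H a separate reduction. Three stereocentres (C1, C8a, C7) must be set in the open chain A5, two of them adjacent and one quaternary. Initiation must choose among three π-systems beside a neopentyl centre.
- Comparison: ring-forming step economy is better than in the chosen plan, and this is its clear advantage. Stereochemical content is lower: the Cope step transfers geometry into C4 and C3a stereospecifically, while the metathesis creates no stereocentre. The two plans are equal in leaving the trans fusion to a later reduction and in sharing the same arene endgame.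

Alternative 3: The cut is C1–C2. Anodic oxidation of the silyl ketene acetal in A7 (carbon anode, LiClO4 electrolyte) would give a radical cation that the tethered silyl enol ether traps, closing the cyclopentanone and giving γ-keto ester A6.
- In favour: the quaternary carbon is made directly by umpolung of two enol ethers without prefunctionalisation. Five-membered closure is kinetically easy. C3a becomes α to a ketone, so the ring fusion could be equilibrated to the more stable isomer.
- Against: no strong element controls which face of the ketene acetal is attacked (methyl versus ester at C1). The isopropenyl group can itself be oxidised or intercept the radical cation. The C3 ketone must be removed afterwards in several steps. A7 presupposes a cycloheptane with the C4 carbinol and three further stereocentres, which is the hard part of the molecule.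
- Comparison: it forms the five-membered ring where the chosen plan forms the seven-membered ring, so the hard C4–C3a bond is not addressed. Its correctable ring fusion is equal to or better than resting the fusion on one directed hydrogenation. It is equal in the arene endgame from the C1 ester, and weaker in stereocontrol at C1 and in step count.

Key step: step 12

Assumption: the D-valine-derived lithioenamine in toluene with one equivalent of HMPA is taken to be methylated on the face that gives (S)-5; the sense reverses without HMPA, so either outcome is corrected within the same step.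

Assumption: pent-4-yn-2-ol is used as the racemate; its carbinol carbon is oxidised in step 10, so 10, 11, 12, 14 and 15 are pairs of epimers at that carbon only.

Step 1
Reactants: 1 methyl 2-oxocyclopentane-1-carboxylate; 2 D-valine tert-butyl ester
Product: 3 methyl 2-{[(2R)-1-tert-butoxy-3-methyl-1-oxobutan-2-yl]amino}cyclopent-1-ene-1-carboxylate
Conditions: BF3·OEt2 (cat.), benzene, reflux, azeotropic removal of water
Reagents that add atoms: none
Why: Condensation of a β-keto ester with a primary amine gives the hydrogen-bonded vinylogous carbamate (enamine formation); the valine ester is the chiral controller for step 2.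

Step 2
Reactants: 3 enamine
Product: 5 methyl (1S)-1-methyl-2-oxocyclopentane-1-carboxylate, via methylated ketimine 4 (not isolated)
Conditions: LDA, toluene, HMPA (1 equiv), −78 °C; MeI; then 1 M HCl (aq), rt
Reagents that add atoms: iodomethane, CI; water, O
Why: Chiral lithioenamine alkylation: lithium is held by the nitrogen and both ester carbonyls, and the isopropyl group with the ligand on lithium leaves one face of the aza-enolate open to iodomethane, which sets quaternary C1. Acid hydrolysis of the ketimine returns the ketone and the auxiliary.

Step 3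
Reactants: 5 methyl (1S)-1-methyl-2-oxocyclopentane-1-carboxylate
Product: 6 methyl (1S)-1-methyl-2-(trifluoromethylsulfonyloxy)cyclopent-2-ene-1-carboxylate
Conditions: KHMDS, THF, −78 °C; PhNTf2, −78 → 0 °C
Reagents that add atoms: N-phenylbis(trifluoromethanesulfonimide), O=S(=O)(N(c1ccccc1)S(=O)(=O)C(F)(F)F)C(F)(F)F
Why: Only the CH2 side of the ketone can be enolised, so O-triflation of the potassium enolate gives a single enol triflate and leaves the quaternary centre untouched.

Step 4
Reactants: 6 enol triflate ester
Product: 7 [(1R)-1-methyl-2-(trifluoromethylsulfonyloxy)cyclopent-2-en-1-yl]methanol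
Conditions: DIBAL-H, CH2Cl2, −78 → 0 °C
Reagents that add atoms: none
Why: Hydride reduction of the ester to the primary alcohol; enol triflates tolerate DIBAL-H at low temperature. The descriptor changes only because the substituent priorities change.

Step 5
Reactants: 7 triflate alcohol
Product: 8 (5R)-5-[(tert-butyldimethylsilyloxy)methyl]-5-methylcyclopent-1-en-1-yl trifluoromethanesulfonate
Conditions: TBSCl, imidazole, DMF, rt
Reagents that add atoms: tert-butyldimethylsilyl chloride, CC(C)(C)[Si](C)(C)Cl
Why: Silylation of a primary alcohol; the ether protects the hydroxyl from O–H insertion in step 9 and can later be removed beside the tertiary silyl ether.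

Step 6
Reactants: 9 pent-4-yn-2-ol
Product: 10 triethyl(pent-4-yn-2-yloxy)silane
Conditions: Et3SiCl, imidazole, CH2Cl2, 0 °C → rt
Reagents that add atoms: chlorotriethylsilane, CC[Si](Cl)(CC)CC
Why: Silylation of the secondary alcohol; a free hydroxyl would capture the copper carbenoid in step 9, and the triethylsilyl ether can be cleaved by mild acid without loss of the primary TBS ether.

Step 7
Reactants: 8 enol triflate; 10 silylated alkyne
Product: 11 tert-butyl{[(1S)-1-methyl-2-(4-triethylsilyloxypent-1-yn-1-yl)cyclopent-2-en-1-yl]methoxy}dimethylsilane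
Conditions: PdCl2(PPh3)2 (cat.), CuI (cat.), iPr2NH, THF, rt
Reagents that add atoms: none
Why: Sonogashira coupling of an enol triflate with a terminal alkyne; it proceeds at room temperature and leaves both silyl ethers alone.

Step 8
Reactants: 11 enyne
Product: 12 tert-butyl{[(1S)-1-methyl-2-[(1Z)-4-triethylsilyloxypent-1-en-1-yl]cyclopent-2-en-1-yl]methoxy}dimethylsilane
Conditions: H2 (1 atm), Pd/CaCO3 (Pb-poisoned), quinoline, EtOAc, rt
Reagents that add atoms: none
Why: Syn semi-hydrogenation of the alkyne on poisoned palladium gives the Z-alkene, which fixes the later cis relation of the two cyclopropane substituents; the trisubstituted ring alkene is not reduced.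

Step 9
Reactants: 12 Z-diene; 13 ethyl diazoacetate
Product: 15 ethyl (1R,2R,3S)-2-{(5S)-5-[(tert-butyldimethylsilyloxy)methyl]-5-methylcyclopent-1-en-1-yl}-3-(2-hydroxypropyl)cyclopropane-1-carboxylate, via triethylsilyl ether 14 (not isolated)
Conditions: (CuOTf)2·C6H6 (cat.), (S,S)-tBu-box (cat.), CH2Cl2, rt, slow addition of 13; then PPTS, EtOH, rt
Reagents that add atoms: none
Why: Copper-carbenoid cyclopropanation of a conjugated diene: the electrophilic carbenoid attacks the less substituted, less hindered Z-alkene, keeps its geometry (substituents cis) and places the ester away from both (anti). The S,S ligand is chosen by analogy with the 1R ester carbon it gives with styrenes and dienes, the cyclopentenyl-bearing carbon playing the part of the aryl-bearing one; PPTS in ethanol then cleaves only the secondary triethylsilyl ether.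

Step 10
Reactants: 15 cyclopropyl carbinol
Product: 16 ethyl (1R,2R,3S)-2-{(5S)-5-[(tert-butyldimethylsilyloxy)methyl]-5-methylcyclopent-1-en-1-yl}-3-(2-oxopropyl)cyclopropane-1-carboxylate
Conditions: DMP (1,1,1-triacetoxy-1,2-benziodoxol-3-one), NaHCO3, CH2Cl2, 0 °C → rt
Reagents that add atoms: none
Why: Buffered periodinane oxidation of a secondary alcohol to the methyl ketone; neutral conditions leave the vinylcyclopropane and silyl ether intact and remove the epimeric carbinol centre.

Step 11
Reactants: 16 cyclopropyl methyl ketone
Product: 17 ethyl 2-{(5S)-5-[(tert-butyldimethylsilyloxy)methyl]-5-methylcyclopent-1-en-1-yl}-3-[(1Z)-2-(tert-butyldimethylsilyloxy)prop-1-en-1-yl]cyclopropane-1-carboxylate (ring configuration as in 16)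
Conditions: TBSOTf, Et3N, CH2Cl2, −78 → 0 °C
Reagents that add atoms: tert-butyldimethylsilyl trifluoromethanesulfonate, CC(C)(C)[Si](C)(C)OS(=O)(=O)C(F)(F)F
Why: Soft enolisation with silyl triflate and amine goes towards the CH2 next to the cyclopropane (more substituted, conjugated enol ether) and gives the isomer with the siloxy group cis to the cyclopropyl carbon (Z), the usual result for alkyl methyl ketones. The cyclopropane ester is not enolised.

Step 12
Reactants: 17 cis-divinylcyclopropane
Product: 18 ethyl 4-(tert-butyldimethylsilyloxy)-1-[(tert-butyldimethylsilyloxy)methyl]-1,4-dimethyl-1,2,3,3a,4,7-hexahydroazulene-7-carboxylate (3a-H cis to 4-OSi; 1-CH3 and 7-H on the face of 3a-H)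
Conditions: toluene (degassed, 0.02 M), 100 °C, sealed silanised tube
Reagents that add atoms: none
Why: A concerted [3,3] shift of the hexa-1,5-diene formed by the enol ether C=C, the cyclopropane bond between the vinyl-bearing carbons and the cyclopentene C=C; the strained σ-bond breaks as C4–C3a forms, and both new ring alkenes come out cis, which requires the boat array with both vinyl groups folded over the three-membered ring. The closest known reaction type is the cis-divinylcyclopropane to cyclohepta-1,4-diene rearrangement with a silyl enol ether terminus. The seven-membered ring closes through the sigmatropic shift itself (three-membered ring expanded to seven, the two termini bonding suprafacially), not through an ionic cyclisation. C4 is set by the enol ether geometry: the inside Z substituent (OSi) ends cis to the inside hydrogen of the cyclopentene terminus (the C3a hydrogen) and the outside methyl ends trans to it. C3a is set by the cyclopentene face presented to the enol ether, which the cyclopropane configuration from step 9 fixes as the face carrying CH2OSi, so C3a–H ends cis to the C1 methyl. C7 is unchanged, and because the ester was trans to both vinyl groups it ends cis to the C4 methyl. The step needs the cis, Z, anti-ester isomer only: a trans-divinyl isomer does not reach the boat below about 180 °C and a terminal enol ether regioisomer cannot rearrange, so neither leaks into a wrong diastereomer. Release of ring strain makes the step irreversible and pays for the crowded bond; the inside siloxy group is why about 100 °C is expected rather than room temperature.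

Step 13
Reactants: 18 bis-silyl ether
Product: 19 ethyl 4-(tert-butyldimethylsilyloxy)-1-(hydroxymethyl)-1,4-dimethyl-1,2,3,3a,4,7-hexahydroazulene-7-carboxylate
Conditions: HF·pyridine, pyridine, THF, 0 °C → rt
Reagents that add atoms: none
Why: Buffered fluoride cleaves the primary silyl ether far faster than the hindered tertiary one; the mildly acidic, non-basic medium does not move the doubly allylic C7 hydrogen.

Step 14
Reactants: 19 diene alcohol
Product: 20 ethyl 4-(tert-butyldimethylsilyloxy)-1-(hydroxymethyl)-1,4-dimethyldecahydroazulene-7-carboxylate (trans-fused; 8a-H cis to CH2OH)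
Conditions: [Ir(cod)(PCy3)(py)]PF6 (cat.), H2 (1 atm), CH2Cl2, rt
Reagents that add atoms: none
Why: Hydroxyl-directed homogeneous hydrogenation: the cationic iridium binds the homoallylic CH2OH on C1 and delivers hydrogen to C8=C8a from that face, so 8a-H is cis to CH2OH and trans to 3a-H. The C5=C6 alkene is reduced in the same operation, and the silylated C4 oxygen cannot compete as a directing group.

Step 15
Reactants: 20 hydroxy ester
Product: 21 ethyl 4-(tert-butyldimethylsilyloxy)-1-formyl-1,4-dimethyldecahydroazulene-7-carboxylate
Conditions: DMP, NaHCO3, CH2Cl2, rt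
Reagents that add atoms: none
Why: Periodinane oxidation of the neopentyl primary alcohol to an aldehyde that cannot enolise or epimerise.

Step 16
Reactants: 22 phloroglucinol
Product: 23 1,3,5-tris(methoxymethoxy)benzene
Conditions: MOMCl, iPr2NEt, CH2Cl2, 0 °C → rt
Reagents that add atoms: chloromethyl methyl ether, COCCl
Why: O-alkylation of the triphenol with a hard electrophile; the acetal oxygens later direct lithiation and are removable without strong acid.

Step 17
Reactants: 21 aldehyde; 23 tris(methoxymethoxy)benzene
Product: 25 ethyl 4-(tert-butyldimethylsilyloxy)-1-{hydroxy[2,4,6-tris(methoxymethoxy)phenyl]methyl}-1,4-dimethyldecahydroazulene-7-carboxylate (both carbinol epimers), via aryllithium 24 (not isolated)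
Conditions: n-BuLi, THF, 0 °C (on 23); then 21, −78 °C; NH4Cl (aq)
Reagents that add atoms: none
Why: Directed ortho-lithiation between two acetal oxygens, then 1,2-addition of the aryllithium to the aldehyde, which at −78 °C is much faster than attack on the α-branched ester. The carbinol configuration does not matter because step 18 erases it.

Step 18
Reactants: 25 benzylic carbinol; 26 trimethyl(2-methylprop-2-en-1-yl)silane
Product: 27 ethyl 4-(tert-butyldimethylsilyloxy)-1,4-dimethyl-1-{(1R)-3-methyl-1-[2,4,6-tris(methoxymethoxy)phenyl]but-3-en-1-yl}decahydroazulene-7-carboxylate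
Conditions: BF3·OEt2 (0.3 equiv), CH2Cl2, −78 → −40 °C
Reagents that add atoms: none
Why: Hosomi–Sakurai-type benzylic substitution: the Lewis acid ionises the carbinol to a cation stabilised by three ring oxygens (an O-alkylated quinone methide) that has no β-hydrogen to lose, and the allylsilane, which cannot transfer hydride, adds to it. The cation should hold the C1 methyl in its plane (least 1,3-allylic strain with the ortho oxygen) and be attacked anti to the larger ring-fusion branch, which gives R at C1′.

Step 19
Reactants: 27 methallyl compound
Product: 28 ethyl 4-(tert-butyldimethylsilyloxy)-1,4-dimethyl-1-{(1R)-3-methyl-1-[2,4,6-tris(methoxymethoxy)phenyl]butyl}decahydroazulene-7-carboxylate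
Conditions: H2 (1 atm), Pd/C, EtOAc, rt
Reagents that add atoms: none
Why: Heterogeneous hydrogenation of the 1,1-disubstituted alkene gives the isobutyl group; it is placed here because no other alkene is present yet.

Step 20
Reactants: 28 ester
Product: 30 7-acetyl-4-(tert-butyldimethylsilyloxy)-1,4-dimethyl-1-{(1R)-3-methyl-1-[2,4,6-tris(methoxymethoxy)phenyl]butyl}decahydroazulene, via N-methoxy-N-methylamide 29 (not isolated)
Conditions: MeNH(OMe)·HCl, iPrMgCl, THF, −20 °C; then MeMgBr, 0 °C; NH4Cl (aq)
Reagents that add atoms: methylmagnesium bromide, C[Mg]Br; N,O-dimethylhydroxylamine hydrochloride, CNOC.Cl (its atoms stay only in 29)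
Why: One-pot conversion of an ester to a ketone: the magnesium amide gives the N-methoxy-N-methylamide, whose chelated tetrahedral adduct with the methyl Grignard reagent does not collapse until work-up, so over-addition is avoided. Low temperature and the magnesium counter-ion should keep C7 from epimerising.

Step 21
Reactants: 30 methyl ketone
Product: 31 4-(tert-butyldimethylsilyloxy)-1,4-dimethyl-1-{(1R)-3-methyl-1-[2,4,6-tris(methoxymethoxy)phenyl]butyl}-7-(prop-1-en-2-yl)decahydroazulene
Conditions: Ph3PCH3Br, KHMDS, THF, 0 °C → rt
Reagents that add atoms: methyltriphenylphosphonium bromide, C[P+](c1ccccc1)(c1ccccc1)c1ccccc1.[Br-]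
Why: Wittig methylenation of the methyl ketone gives the isopropenyl group; a slight excess of salt over base keeps the medium free of amide base and protects C7.

Step 22
Reactants: 31 tris-acetal
Product: 32 2-{(1R)-1-[4-(tert-butyldimethylsilyloxy)-1,4-dimethyl-7-(prop-1-en-2-yl)decahydroazulen-1-yl]-3-methylbutyl}benzene-1,3,5-triol
Conditions: ZnBr2, n-PrSH, CH2Cl2, 0 °C
Reagents that add atoms: none
Why: Lewis acid and thiol cleave aryl methoxymethyl ethers within minutes; the tertiary silyl ether and the alkene are left alone, and the thiol traps the CH2OMe fragment that would otherwise alkylate the free phloroglucinol.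

Step 23
Reactants: 32 alkylphloroglucinol
Product: 34 silyl ether of the target (3,5-diformyl compound with C4–OSi), via bis(iminium) salt 33 (not isolated)
Conditions: POCl3, DMF, EtOAc, 0 °C → rt; then NaOAc (aq), rt
Reagents that add atoms: N,N-dimethylformamide, CN(C)C=O; water, O
Why: Vilsmeier–Haack formylation: the two free ring positions, each between two hydroxyls, are the most nucleophilic sites and take one chloroiminium ion each; buffered hydrolysis then frees the aldehydes. The tertiary alcohol is still silylated, so the reagent cannot dehydrate it.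

Step 24
Reactants: 34 silyl ether
Product: 35 target CNP0594576.1
Conditions: HF (48 % aq.), MeCN, 0 °C → rt
Reagents that add atoms: none
Why: Fluoride cleavage of the hindered tertiary silyl ether in weakly acidic medium, which the isopropenyl group, the aldehydes and the phenols should tolerate; no stereocentre is touched.

Compound list

1 | methyl 2-oxocyclopentane-1-carboxylate | COC(=O)C1CCCC1=O | starting material
2 | D-valine tert-butyl ester | CC(C)[C@@H](N)C(=O)OC(C)(C)C | starting material
3 | methyl 2-{[(2R)-1-tert-butoxy-3-methyl-1-oxobutan-2-yl]amino}cyclopent-1-ene-1-carboxylate | COC(=O)C1=C(N[C@H](C(C)C)C(=O)OC(C)(C)C)CCC1 | intermediate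
4 | methyl (1S)-2-{[(2R)-1-tert-butoxy-3-methyl-1-oxobutan-2-yl]imino}-1-methylcyclopentane-1-carboxylate | COC(=O)[C@@]1(C)CCCC1=N[C@H](C(C)C)C(=O)OC(C)(C)C | intermediate
5 | methyl (1S)-1-methyl-2-oxocyclopentane-1-carboxylate | COC(=O)[C@@]1(C)CCCC1=O | intermediate
6 | methyl (1S)-1-methyl-2-(trifluoromethylsulfonyloxy)cyclopent-2-ene-1-carboxylate | COC(=O)[C@@]1(C)CCC=C1OS(=O)(=O)C(F)(F)F | intermediate
7 | [(1R)-1-methyl-2-(trifluoromethylsulfonyloxy)cyclopent-2-en-1-yl]methanol | OC[C@@]1(C)CCC=C1OS(=O)(=O)C(F)(F)F | intermediate
8 | (5R)-5-[(tert-butyldimethylsilyloxy)methyl]-5-methylcyclopent-1-en-1-yl trifluoromethanesulfonate | CC(C)(C)[Si](C)(C)OC[C@@]1(C)CCC=C1OS(=O)(=O)C(F)(F)F | intermediate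
9 | pent-4-yn-2-ol (racemic) | CC(O)CC#C | starting material
10 | triethyl(pent-4-yn-2-yloxy)silane (racemic) | CC(CC#C)O[Si](CC)(CC)CC | intermediate
11 | tert-butyl{[(1S)-1-methyl-2-(4-triethylsilyloxypent-1-yn-1-yl)cyclopent-2-en-1-yl]methoxy}dimethylsilane (both epimers at the chain carbinol carbon) | CC(CC#CC1=CCC[C@]1(C)CO[Si](C)(C)C(C)(C)C)O[Si](CC)(CC)CC | intermediate
12 | tert-butyl{[(1S)-1-methyl-2-[(1Z)-4-triethylsilyloxypent-1-en-1-yl]cyclopent-2-en-1-yl]methoxy}dimethylsilane (both epimers at the chain carbinol carbon) | CC(C/C=C\C1=CCC[C@]1(C)CO[Si](C)(C)C(C)(C)C)O[Si](CC)(CC)CC | intermediate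
13 | ethyl diazoacetate | CCOC(=O)C=[N+]=[N-] | starting material
14 | ethyl (1R,2R,3S)-2-{(5S)-5-[(tert-butyldimethylsilyloxy)methyl]-5-methylcyclopent-1-en-1-yl}-3-(2-triethylsilyloxypropyl)cyclopropane-1-carboxylate (ring substituents at C2 and C3 cis, ester trans to both) | CCOC(=O)[C@H]1[C@H](C2=CCC[C@]2(C)CO[Si](C)(C)C(C)(C)C)[C@@H]1CC(C)O[Si](CC)(CC)CC | intermediate
15 | ethyl (1R,2R,3S)-2-{(5S)-5-[(tert-butyldimethylsilyloxy)methyl]-5-methylcyclopent-1-en-1-yl}-3-(2-hydroxypropyl)cyclopropane-1-carboxylate | CCOC(=O)[C@H]1[C@H](C2=CCC[C@]2(C)CO[Si](C)(C)C(C)(C)C)[C@@H]1CC(C)O | intermediate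
16 | ethyl (1R,2R,3S)-2-{(5S)-5-[(tert-butyldimethylsilyloxy)methyl]-5-methylcyclopent-1-en-1-yl}-3-(2-oxopropyl)cyclopropane-1-carboxylate | CCOC(=O)[C@H]1[C@H](C2=CCC[C@]2(C)CO[Si](C)(C)C(C)(C)C)[C@@H]1CC(C)=O | intermediate
17 | ethyl 2-{(5S)-5-[(tert-butyldimethylsilyloxy)methyl]-5-methylcyclopent-1-en-1-yl}-3-[(1Z)-2-(tert-butyldimethylsilyloxy)prop-1-en-1-yl]cyclopropane-1-carboxylate (alkenyl groups cis, ester trans to both, ring configuration as in 16) | CCOC(=O)[C@H]1[C@H](C2=CCC[C@]2(C)CO[Si](C)(C)C(C)(C)C)[C@@H]1/C=C(/C)O[Si](C)(C)C(C)(C)C | intermediate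
18 | ethyl 4-(tert-butyldimethylsilyloxy)-1-[(tert-butyldimethylsilyloxy)methyl]-1,4-dimethyl-1,2,3,3a,4,7-hexahydroazulene-7-carboxylate (3a-H cis to 4-OSi, to 1-CH3 and to 7-H) | CCOC(=O)[C@@H]1C=C[C@@](C)(O[Si](C)(C)C(C)(C)C)[C@@H]2CC[C@](C)(CO[Si](C)(C)C(C)(C)C)C2=C1 | intermediate
19 | ethyl 4-(tert-butyldimethylsilyloxy)-1-(hydroxymethyl)-1,4-dimethyl-1,2,3,3a,4,7-hexahydroazulene-7-carboxylate (configuration as in 18) | CCOC(=O)[C@@H]1C=C[C@@](C)(O[Si](C)(C)C(C)(C)C)[C@@H]2CC[C@](C)(CO)C2=C1 | intermediate
20 | ethyl 4-(tert-butyldimethylsilyloxy)-1-(hydroxymethyl)-1,4-dimethyldecahydroazulene-7-carboxylate (trans-fused, 8a-H cis to CH2OH, other centres as in 18) | CCOC(=O)[C@@H]1CC[C@@](C)(O[Si](C)(C)C(C)(C)C)[C@@H]2CC[C@](C)(CO)[C@H]2C1 | intermediate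
21 | ethyl 4-(tert-butyldimethylsilyloxy)-1-formyl-1,4-dimethyldecahydroazulene-7-carboxylate (configuration as in 20) | CCOC(=O)[C@@H]1CC[C@@](C)(O[Si](C)(C)C(C)(C)C)[C@@H]2CC[C@](C)(C=O)[C@H]2C1 | intermediate
22 | phloroglucinol (benzene-1,3,5-triol) | Oc1cc(O)cc(O)c1 | starting material
23 | 1,3,5-tris(methoxymethoxy)benzene | COCOc1cc(OCOC)cc(OCOC)c1 | intermediate
24 | 2,4,6-tris(methoxymethoxy)phenyllithium | [Li]c1c(OCOC)cc(OCOC)cc1OCOC | intermediate
25 | ethyl 4-(tert-butyldimethylsilyloxy)-1-{hydroxy[2,4,6-tris(methoxymethoxy)phenyl]methyl}-1,4-dimethyldecahydroazulene-7-carboxylate (both carbinol epimers, ring configuration as in 20) | CCOC(=O)[C@@H]1CC[C@@](C)(O[Si](C)(C)C(C)(C)C)[C@@H]2CC[C@](C)(C(O)c3c(OCOC)cc(OCOC)cc3OCOC)[C@H]2C1 | intermediate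
26 | trimethyl(2-methylprop-2-en-1-yl)silane | C=C(C)C[Si](C)(C)C | starting material
27 | ethyl 4-(tert-butyldimethylsilyloxy)-1,4-dimethyl-1-{(1R)-3-methyl-1-[2,4,6-tris(methoxymethoxy)phenyl]but-3-en-1-yl}decahydroazulene-7-carboxylate | CCOC(=O)[C@@H]1CC[C@@](C)(O[Si](C)(C)C(C)(C)C)[C@@H]2CC[C@](C)([C@@H](CC(C)=C)c3c(OCOC)cc(OCOC)cc3OCOC)[C@H]2C1 | intermediate
28 | ethyl 4-(tert-butyldimethylsilyloxy)-1,4-dimethyl-1-{(1R)-3-methyl-1-[2,4,6-tris(methoxymethoxy)phenyl]butyl}decahydroazulene-7-carboxylate | CCOC(=O)[C@@H]1CC[C@@](C)(O[Si](C)(C)C(C)(C)C)[C@@H]2CC[C@](C)([C@@H](CC(C)C)c3c(OCOC)cc(OCOC)cc3OCOC)[C@H]2C1 | intermediate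
29 | N-methoxy-N-methylamide corresponding to ester 28 | CON(C)C(=O)[C@@H]1CC[C@@](C)(O[Si](C)(C)C(C)(C)C)[C@@H]2CC[C@](C)([C@@H](CC(C)C)c3c(OCOC)cc(OCOC)cc3OCOC)[C@H]2C1 | intermediate
30 | 7-acetyl-4-(tert-butyldimethylsilyloxy)-1,4-dimethyl-1-{(1R)-3-methyl-1-[2,4,6-tris(methoxymethoxy)phenyl]butyl}decahydroazulene | CC(=O)[C@@H]1CC[C@@](C)(O[Si](C)(C)C(C)(C)C)[C@@H]2CC[C@](C)([C@@H](CC(C)C)c3c(OCOC)cc(OCOC)cc3OCOC)[C@H]2C1 | intermediate
31 | 4-(tert-butyldimethylsilyloxy)-1,4-dimethyl-1-{(1R)-3-methyl-1-[2,4,6-tris(methoxymethoxy)phenyl]butyl}-7-(prop-1-en-2-yl)decahydroazulene | C=C(C)[C@@H]1CC[C@@](C)(O[Si](C)(C)C(C)(C)C)[C@@H]2CC[C@](C)([C@@H](CC(C)C)c3c(OCOC)cc(OCOC)cc3OCOC)[C@H]2C1 | intermediate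
32 | 2-{(1R)-1-[4-(tert-butyldimethylsilyloxy)-1,4-dimethyl-7-(prop-1-en-2-yl)decahydroazulen-1-yl]-3-methylbutyl}benzene-1,3,5-triol | C=C(C)[C@@H]1CC[C@@](C)(O[Si](C)(C)C(C)(C)C)[C@@H]2CC[C@](C)([C@@H](CC(C)C)c3c(O)cc(O)cc3O)[C@H]2C1 | intermediate
33 | bis(N,N-dimethyliminium) dichloride of 34 (both formyl carbons as CH=NMe2+) | C=C(C)[C@@H]1CC[C@@](C)(O[Si](C)(C)C(C)(C)C)[C@@H]2CC[C@](C)([C@@H](CC(C)C)c3c(O)c(C=[N+](C)C)c(O)c(C=[N+](C)C)c3O)[C@H]2C1.[Cl-].[Cl-] | intermediate
34 | C4 tert-butyldimethylsilyl ether of the target | C=C(C)[C@@H]1CC[C@@](C)(O[Si](C)(C)C(C)(C)C)[C@@H]2CC[C@](C)([C@@H](CC(C)C)c3c(O)c(C=O)c(O)c(C=O)c3O)[C@H]2C1 | intermediate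
35 | 5-{(1R)-1-[(1S,3aR,4R,7R,8aS)-4-hydroxy-1,4-dimethyl-7-(prop-1-en-2-yl)decahydroazulen-1-yl]-3-methylbutyl}-2,4,6-trihydroxybenzene-1,3-dicarbaldehyde (CNP0594576.1) | C=C(C)[C@@H]1CC[C@@](C)(O)[C@@H]2CC[C@](C)([C@@H](CC(C)C)c3c(O)c(C=O)c(O)c(C=O)c3O)[C@H]2C1 | target

Total step count: 24. Longest linear sequence: 22 steps (steps 1–5, 7–15, 17–24); steps 6 and 16 are one-step side branches.

Steps least certain to work

Step 12 (key step, with the enol ether geometry from step 11 on which it depends). The rearrangement may be slow, because the siloxy group must take the inside position of the boat and the CH2OSi group on C1 lies on the face where the bond forms. Long heating then invites loss of the enol silyl group back to the ketone, which as a cis-alkyl vinylcyclopropane can undergo a homodienyl 1,5-hydrogen shift. Any E-enol ether or terminal enol ether carried over from step 11 would lead to the C4 epimer or to no reaction, and traces of base could move the doubly allylic C7 hydrogen. Fallback, from 16 back to 18: the ketone is silylated under equilibrating conditions (Me3SiCl, NaI, Et3N, MeCN), which funnel regio- and geometric isomers to the conjugated Z trimethylsilyl enol ether F1, whose smaller inside group should lower the barrier. Thermolysis gives the tertiary trimethylsilyl ether F2. Brief PPTS in methanol at 0 °C frees the tertiary allylic alcohol F3 without touching the primary TBS ether, and TBSOTf with 2,6-lutidine converts F3 into 18.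

Step 9. Carbene transfer may go to the wrong alkene face (the ligand's preference is inferred by analogy, and the twisted diene beside the quaternary centre may bias the faces itself), to the ring alkene, or with poor anti selectivity; carbene dimerisation wastes diazo ester. Fallback, from 10 and 8 back to 14: rhodium-catalysed trans-hydroboration of 10 with pinacolborane ([Rh(cod)Cl]2, P(iPr)3, Et3N) gives the (Z)-alkenylboronate F4. This single, unhindered alkene with no resident stereocentre nearby is cyclopropanated with 13 under copper and bis(oxazoline) control (CuOTf with tBu-box, whichever enantiomer leads from F4 to the cyclopropane configuration of 14) to the cyclopropylboronate F5, whose enantiomeric purity can be checked and raised before use. A Suzuki–Miyaura coupling of F5 with 8 (Pd(OAc)2, SPhos, K3PO4, toluene–water), which proceeds with retention at the cyclopropyl carbon, gives 14.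

Step 14. The iridium hydride may migrate the alkenes (C5=C6 towards conjugation with the ester, or C8=C8a away from the directing group) before adding hydrogen, or the catalyst may deactivate before the hindered trisubstituted alkene is reduced. Fallback, from 19 back to 20: diimide generated from 2-nitrobenzenesulfonyl hydrazide and Et3N reduces only the disubstituted alkene and gives the mono-alkene alcohol F6. The remaining C8=C8a alkene is then hydrogenated under hydroxyl direction with a cationic rhodium catalyst ([Rh(nbd)(dppb)]BF4, H2 at about 50 bar, CH2Cl2), to give 20.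

Step 18. Facial discrimination in the capture of the benzylic cation may be weak or reversed, because the two ring branches on C1 (CH2 and CH) differ only modestly in size. A neighbouring acetal oxygen may also close onto the cation, or an acetal may be lost to the Lewis acid. Fallback, from 21 back to 28, with the order of bond formation reversed so that hydride and not carbon enters the cation: isobutylmagnesium bromide with CeCl3 adds to 21 to give the secondary carbinol F7; DMP oxidation gives the isobutyl ketone F8; the aryl reagent 24, transmetallated with CeCl3, adds to give the tertiary benzylic alcohol F9; ionic hydrogenation (Et3SiH, BF3·OEt2, −78 °C) gives 28 directly. If the same face of the cation is preferred, this gives the opposite benzylic configuration to the methallylation, so it corrects a reversed bias. If the bias is merely weak, the epimers must be separated at 27 or 28.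

Step 23. Hydrogen chloride released during iminium formation may add to or isomerise the isopropenyl group, the second formylation may stall on the deactivated ring, and O-formates may persist. Fallback, from 31 back to 34, formylating before the phenols are freed and without acid: directed lithiation of 31 between two acetal oxygens (n-BuLi, TMEDA, THF, 0 °C) and DMF give the monoaldehyde F10. The aldehyde is masked in situ as its lithium amino-alkoxide (lithium N,N,N′-trimethylethylenediamide), and a second lithiation and DMF quench give the dialdehyde F11. Its acetals, now each ortho to a formyl group, fall off with dilute HCl in methanol–THF at room temperature to give 34.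

## Further compounds

F1 | step 12 | ethyl 2-{(5S)-5-[(tert-butyldimethylsilyloxy)methyl]-5-methylcyclopent-1-en-1-yl}-3-[(1Z)-2-(trimethylsilyloxy)prop-1-en-1-yl]cyclopropane-1-carboxylate | CCOC(=O)[C@H]1[C@H](C2=CCC[C@]2(C)CO[Si](C)(C)C(C)(C)C)[C@@H]1/C=C(/C)O[Si](C)(C)C
F2 | step 12 | ethyl 1-[(tert-butyldimethylsilyloxy)methyl]-1,4-dimethyl-4-(trimethylsilyloxy)-1,2,3,3a,4,7-hexahydroazulene-7-carboxylate | CCOC(=O)[C@@H]1C=C[C@@](C)(O[Si](C)(C)C)[C@@H]2CC[C@](C)(CO[Si](C)(C)C(C)(C)C)C2=C1
F3 | step 12 | ethyl 1-[(tert-butyldimethylsilyloxy)methyl]-4-hydroxy-1,4-dimethyl-1,2,3,3a,4,7-hexahydroazulene-7-carboxylate | CCOC(=O)[C@@H]1C=C[C@@](C)(O)[C@@H]2CC[C@](C)(CO[Si](C)(C)C(C)(C)C)C2=C1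
F4 | step 9 | triethyl{[(4Z)-5-(4,4,5,5-tetramethyl-1,3,2-dioxaborolan-2-yl)pent-4-en-2-yl]oxy}silane | CC(C/C=C\B1OC(C)(C)C(C)(C)O1)O[Si](CC)(CC)CC
F5 | step 9 | ethyl 2-(4,4,5,5-tetramethyl-1,3,2-dioxaborolan-2-yl)-3-(2-triethylsilyloxypropyl)cyclopropane-1-carboxylate (boryl and alkyl cis, ester trans, configuration matching 14) | CCOC(=O)[C@H]1[C@H](B2OC(C)(C)C(C)(C)O2)[C@@H]1CC(C)O[Si](CC)(CC)CC
F6 | step 14 | ethyl 4-(tert-butyldimethylsilyloxy)-1-(hydroxymethyl)-1,4-dimethyl-1,2,3,3a,4,5,6,7-octahydroazulene-7-carboxylate | CCOC(=O)[C@@H]1CC[C@@](C)(O[Si](C)(C)C(C)(C)C)[C@@H]2CC[C@](C)(CO)C2=C1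
F7 | step 18 | ethyl 4-(tert-butyldimethylsilyloxy)-1-(1-hydroxy-3-methylbutyl)-1,4-dimethyldecahydroazulene-7-carboxylate | CCOC(=O)[C@@H]1CC[C@@](C)(O[Si](C)(C)C(C)(C)C)[C@@H]2CC[C@](C)(C(O)CC(C)C)[C@H]2C1
F8 | step 18 | ethyl 4-(tert-butyldimethylsilyloxy)-1,4-dimethyl-1-(3-methylbutanoyl)decahydroazulene-7-carboxylate | CCOC(=O)[C@@H]1CC[C@@](C)(O[Si](C)(C)C(C)(C)C)[C@@H]2CC[C@](C)(C(=O)CC(C)C)[C@H]2C1
F9 | step 18 | ethyl 4-(tert-butyldimethylsilyloxy)-1-{1-hydroxy-3-methyl-1-[2,4,6-tris(methoxymethoxy)phenyl]butyl}-1,4-dimethyldecahydroazulene-7-carboxylate | CCOC(=O)[C@@H]1CC[C@@](C)(O[Si](C)(C)C(C)(C)C)[C@@H]2CC[C@](C)(C(O)(CC(C)C)c3c(OCOC)cc(OCOC)cc3OCOC)[C@H]2C1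
F10 | step 23 | 3-{(1R)-1-[4-(tert-butyldimethylsilyloxy)-1,4-dimethyl-7-(prop-1-en-2-yl)decahydroazulen-1-yl]-3-methylbutyl}-2,4,6-tris(methoxymethoxy)benzaldehyde | C=C(C)[C@@H]1CC[C@@](C)(O[Si](C)(C)C(C)(C)C)[C@@H]2CC[C@](C)([C@@H](CC(C)C)c3c(OCOC)cc(OCOC)c(C=O)c3OCOC)[C@H]2C1
F11 | step 23 | 5-{(1R)-1-[4-(tert-butyldimethylsilyloxy)-1,4-dimethyl-7-(prop-1-en-2-yl)decahydroazulen-1-yl]-3-methylbutyl}-2,4,6-tris(methoxymethoxy)benzene-1,3-dicarbaldehyde | C=C(C)[C@@H]1CC[C@@](C)(O[Si](C)(C)C(C)(C)C)[C@@H]2CC[C@](C)([C@@H](CC(C)C)c3c(OCOC)c(C=O)c(OCOC)c(C=O)c3OCOC)[C@H]2C1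
A1 | alternative 1 | differentiated 2-alkylphloroglucinol (free OH, triisopropylsilyl ether, ethyl ether) on the complete terpene | C=C(C)[C@@H]1CC[C@@](C)(O[Si](CC)(CC)CC)[C@@H]2CC[C@](C)([C@@H](CC(C)C)c3c(O)cc(OCC)cc3O[Si](C(C)C)(C(C)C)C(C)C)[C@H]2C1
A2 | alternative 1 | triisopropylsilyl ynol ether (siloxyalkyne) of the terpene side chain | C=C(C)[C@@H]1CC[C@@](C)(O[Si](CC)(CC)CC)[C@@H]2CC[C@](C)([C@@H](CC(C)C)C#CO[Si](C(C)C)(C(C)C)C(C)C)[C@H]2C1
A3 | alternative 1 | 3-ethoxycyclobut-2-en-1-one | CCOC1=CC(=O)C1
A4 | alternative 2 | bicyclo[5.3.0]decadiene ester from the metathesis cascade | CC3(OCCO3)[C@@H]1CC=C(C)C2=CC[C@](C)(C(=O)OC)[C@H]2C1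
A5 | alternative 2 | acyclic dienyne with allyl, propynyl and butenyl groups | CC1(OCCO1)[C@H](CC=CC)C[C@@H](C#CC)[C@](C)(CC=C)C(=O)OC
A6 | alternative 3 | hydroazulene γ-keto ester | C=C(C)[C@@H]1CC[C@@](C)(O[Si](CC)(CC)CC)[C@@H]2C(=O)C[C@](C)(C(=O)OC)[C@H]2C1
A7 | alternative 3 | cycloheptane carrying a silyl enol ether and a silyl ketene acetal on adjacent ring carbons | C=C(C)[C@@H]1CC[C@@](C)(O[Si](CC)(CC)CC)[C@H](C(=C)O[Si](C)(C)C(C)(C)C)[C@H](C1)C(C)=C(OC)O[Si](C)(C)C
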